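**Retrosynthetic overview**

- The target is traced back to a hexasilylated 8-iodoflavanone; the (Z)-3-methylbuta-1,3-dienyl group at C8 is added last by Sonogashira coupling, cis-semi-reduction and desilylation.
- Key disconnection, C2–C3 of ring C: C2 is a benzylic CH bonded to O1 and to the 2',4'-dioxygenated ring B, so in the open ring A aryl benzyl ether its C–H bond is doubly activated and lies 1,6 to a carbene at C3; carbene C–H insertion closes ring C and sets C2 (S).
- The diazomethyl ketone comes from the methyl ketone by detrifluoroacetylative diazo transfer; the methyl ketone comes from a Mitsunobu etherification (O1–C2) of an iodinated, bis-silylated 2,4,6-trihydroxyacetophenone (ring A) with the ring B/ring D benzylic alcohol.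
- Ring D (trans-2,3-diaryl-dihydrofuran) comes from an enantioselective donor/donor carbene C–H insertion of a diaryl diazomethane, followed by acid-mediated C2 epimerisation to trans.
- Ring order: ring D first, then ring C; rings A and B and the two pendant aryl rings are bought.

Key step: step 17

Abbreviations and labels: TBS = tert-butyldimethylsilyl, MOM = methoxymethyl; ring A = benzo ring of the chromanone, ring C = its pyranone ring (O1, C2, C3, C4), ring B = the resorcinol-type ring on C2 (also the benzo ring of the dihydrobenzofuran), ring D = the dihydrofuran ring.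

Assumption: the sense of induction of the chiral dirhodium catalyst of step 8 is assigned by analogy with related insertions; if a first run shows the opposite sense, the mirror-image catalyst is used. For step 17, the enantiomer of the dirhodium catalyst that delivers 25 is fixed in a first run.

**Route**

Step 1
Reactants: 1 5-bromo-2,4-dihydroxybenzaldehyde
Product: 2 5-bromo-2-hydroxy-4-(methoxymethoxy)benzaldehyde
Conditions: MOMCl (1.05 equiv), i-Pr2NEt, CH2Cl2, 0 °C
Reagents that add atoms: chloromethyl methyl ether, COCCl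
Why: Selective O-alkylation (acetal ether formation) should occur at the 4-hydroxyl, which is the more acidic and is not chelated, while the 2-hydroxyl is held in a hydrogen bond to the formyl group.

Step 2
Reactants: 3 4-hydroxybenzyl alcohol
Product: 4 [4-(methoxymethoxy)phenyl]methanol
Conditions: NaH (1.0 equiv), THF/DMF, 0 °C; MOMCl (1.0 equiv)
Reagents that add atoms: chloromethyl methyl ether, COCCl
Why: One equivalent of NaH forms only the phenoxide, which is alkylated in a Williamson ether synthesis while the benzylic hydroxyl stays free.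

Step 3
Reactants: 2 5-bromo-2-hydroxy-4-(methoxymethoxy)benzaldehyde; 4 [4-(methoxymethoxy)phenyl]methanol
Product: 5 5-bromo-4-(methoxymethoxy)-2-{[4-(methoxymethoxy)phenyl]methoxy}benzaldehyde
Conditions: PPh3, DIAD, THF, 0 °C → rt
Reagents that add atoms: none
Why: Mitsunobu etherification should work because the chelated salicylaldehyde hydroxyl is acidic enough to protonate the betaine and the primary benzylic alcohol is displaced readily; the neutral conditions spare the MOM acetals.

Step 4
Reactants: 6 5-bromoresorcinol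
Product: 7 1-bromo-3,5-bis(methoxymethoxy)benzene
Conditions: MOMCl (2.5 equiv), i-Pr2NEt, CH2Cl2, 0 °C → rt
Reagents that add atoms: chloromethyl methyl ether, COCCl
Why: Standard double O-alkylation of two unhindered phenols gives a bromide that tolerates magnesium insertion.

Step 5
Reactants: 7 1-bromo-3,5-bis(methoxymethoxy)benzene; 5 5-bromo-4-(methoxymethoxy)-2-{[4-(methoxymethoxy)phenyl]methoxy}benzaldehyde
Product: 9 racemic {5-bromo-4-(methoxymethoxy)-2-[[4-(methoxymethoxy)phenyl]methoxy]phenyl}[3,5-bis(methoxymethoxy)phenyl]methanol, via aryl Grignard reagent 8 (not isolated)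
Conditions: 7, Mg turnings, THF, 50 °C; then 5, THF, 0 °C; H2O
Reagents that add atoms: none
Why: Grignard addition to the aldehyde is much faster at 0 °C than any exchange at the ring bromide of 5; the carbinol centre is formed racemic and is removed in step 6.

Step 6
Reactants: 9 racemic diarylmethanol
Product: 10 {5-bromo-4-(methoxymethoxy)-2-[[4-(methoxymethoxy)phenyl]methoxy]phenyl}[3,5-bis(methoxymethoxy)phenyl]methanone
Conditions: Dess–Martin periodinane, NaHCO3, CH2Cl2, rt
Reagents that add atoms: none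
Why: Dess–Martin oxidation of a diaryl carbinol to the benzophenone is reliable, and the bicarbonate buffer protects the MOM acetals.

Step 7
Reactants: 10 diaryl ketone
Product: 11 hydrazone of ketone 10 (E/Z mixture)
Conditions: N2H4·H2O (excess), AcOH (cat.), EtOH, 80 °C
Reagents that add atoms: hydrazine (as monohydrate), NN
Why: Hydrazone condensation of the hindered benzophenone needs heat and acid catalysis, and the MOM ethers, benzyl ether and aryl bromide are inert to hydrazine, which is why acetal protection is carried at this stage and not silyl protection.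

Step 8
Reactants: 11 hydrazone
Product: 13 (2S,3R)-5-bromo-3-[3,5-bis(methoxymethoxy)phenyl]-6-(methoxymethoxy)-2-[4-(methoxymethoxy)phenyl]-2,3-dihydro-1-benzofuran (2,3-cis), via diaryl diazomethane 12 (not isolated)
Conditions: MnO2 (activated), CH2Cl2, rt, filtration through Celite; then Rh2(R-PTAD)4 (dirhodium tetrakis[(R)-N-phthaloyl-(1-adamantyl)glycinate], 1 mol %), CH2Cl2, 0 °C
Reagents that add atoms: none
Why: MnO2 dehydrogenates the hydrazone to the diaryl diazomethane, and the dirhodium catalyst turns it into a donor/donor carbene that undergoes intramolecular 1,5 C–H insertion into the benzylic ether CH2 and closes ring D; the chiral carboxylate ligands should set C3 (R), and the ring-closing geometry places the two aryl groups cis (C2 S), which is corrected in step 10.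

Step 9
Reactants: 13 cis bromide
Product: 15 (2S,3R)-3-[3,5-bis(methoxymethoxy)phenyl]-6-(methoxymethoxy)-2-[4-(methoxymethoxy)phenyl]-2,3-dihydro-1-benzofuran-5-carbaldehyde, via aryllithium 14 (not isolated)
Conditions: n-BuLi (1.1 equiv), THF, −78 °C; DMF, −78 → 0 °C; H2O
Reagents that add atoms: N,N-dimethylformamide, CN(C)C=O
Why: Bromine–lithium exchange at −78 °C is faster than deprotonation at C3, the ortho MOM ether stabilises the aryllithium by chelation, and Bouveault formylation with DMF gives the aldehyde without touching the stereocentres.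

Step 10
Reactants: 15 cis aldehyde
Product: 16 (2R,3R)-3-(3,5-dihydroxyphenyl)-6-hydroxy-2-(4-hydroxyphenyl)-2,3-dihydro-1-benzofuran-5-carbaldehyde (2,3-trans)
Conditions: conc. aq HCl, MeOH/THF, 50 °C, until equilibration is complete
Reagents that add atoms: none
Why: Acid-catalysed acetal cleavage removes the four MOM groups with methanol trapping the formaldehyde, and the same acid should reversibly ionise the C2–O1 bond of ring D to the 4-hydroxybenzyl cation, so that reclosure gives the thermodynamically preferred trans isomer (C2 goes from S to R) while C3 (R) is not involved.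

Step 11
Reactants: 16 tetraphenol aldehyde
Product: 17 (2R,3R)-3-[3,5-bis(TBSO)phenyl]-6-(TBSO)-2-[4-(TBSO)phenyl]-2,3-dihydro-1-benzofuran-5-carbaldehyde
Conditions: TBSCl (6 equiv), imidazole, DMAP (cat.), DMF, rt → 40 °C
Reagents that add atoms: tert-butyldimethylsilyl chloride, CC(C)(C)[Si](C)(C)Cl
Why: Exhaustive silylation of phenols is routine, and the excess reagent and DMAP also cover the chelated 6-hydroxyl next to the formyl group.

Step 12
Reactants: 17 tetra-TBS aldehyde
Product: 18 [(2R,3R)-3-[3,5-bis(TBSO)phenyl]-6-(TBSO)-2-[4-(TBSO)phenyl]-2,3-dihydro-1-benzofuran-5-yl]methanol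
Conditions: i-Bu2AlH, CH2Cl2, −78 °C; aq Rochelle salt
Reagents that add atoms: none
Why: Hydride reduction of the aldehyde at −78 °C gives an aluminium alkoxide that should not trigger migration of the neighbouring aryl silyl group, unlike a basic borohydride medium.

Step 13
Reactants: 19 2,4,6-trihydroxyacetophenone
Product: 20 1-[2-hydroxy-4,6-bis(TBSO)phenyl]ethanone
Conditions: TBSCl (2.1 equiv), imidazole, CH2Cl2/DMF, 0 °C
Reagents that add atoms: tert-butyldimethylsilyl chloride, CC(C)(C)[Si](C)(C)Cl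
Why: Silylation should take the 4-hydroxyl and one ortho hydroxyl and then stop, because the last hydroxyl is chelated to the acetyl carbonyl and is the least nucleophilic.

Step 14
Reactants: 20 bis-silyl ether
Product: 21 1-[2-hydroxy-3-iodo-4,6-bis(TBSO)phenyl]ethanone
Conditions: NIS (1.0 equiv), MeCN, 0 °C → rt
Reagents that add atoms: N-iodosuccinimide, O=C1CCC(=O)N1I
Why: Electrophilic aromatic iodination should go ortho to the free phenol, since the only other open position is flanked by two bulky silyloxy groups; iodine is chosen over bromine so that the later alkynylation at this hindered, electron-rich carbon runs under mild conditions.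

Step 15
Reactants: 21 iodophenol; 18 benzylic alcohol
Product: 22 1-[2-{[(2R,3R)-3-[3,5-bis(TBSO)phenyl]-6-(TBSO)-2-[4-(TBSO)phenyl]-2,3-dihydro-1-benzofuran-5-yl]methoxy}-3-iodo-4,6-bis(TBSO)phenyl]ethanone
Conditions: PPh3, DIAD, THF (concentrated), 0 °C → rt
Reagents that add atoms: none
Why: Mitsunobu etherification joins the two halves under neutral conditions that spare the six aryl silyl ethers, which a carbonate-mediated alkylation with the labile, electron-rich benzylic halide would endanger; the phenol, acidified by the ortho acyl and iodo groups, is a good pronucleophile.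

Step 16
Reactants: 22 methyl ketone
Product: 24 2-diazo-1-[2-{[(2R,3R)-3-[3,5-bis(TBSO)phenyl]-6-(TBSO)-2-[4-(TBSO)phenyl]-2,3-dihydro-1-benzofuran-5-yl]methoxy}-3-iodo-4,6-bis(TBSO)phenyl]ethanone, via trifluoroacetyl ketone 23 (not isolated)
Conditions: LiN(SiMe3)2, THF, −78 °C; CF3CO2CH2CF3, −78 °C; cold 1 M HCl wash; then MsN3, Et3N, H2O (1 equiv), MeCN, rt
Reagents that add atoms: methanesulfonyl azide, CS(=O)(=O)N=[N+]=[N-] (the two diazo nitrogens); 2,2,2-trifluoroethyl trifluoroacetate, O=C(OCC(F)(F)F)C(F)(F)F (trifluoroacetyl group of 23 only, lost again)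
Why: Detrifluoroacetylative (Regitz-type) diazo transfer should work because the kinetic lithium enolate of the methyl ketone is acylated at −78 °C before the ortho silyl group can migrate, and the activated 1,3-diketone then takes up the diazo group and loses trifluoroacetyl as the sulfonamide.

Step 17
Reactants: 24 diazomethyl ketone
Product: 25 (2S)-2-[(2R,3R)-3-[3,5-bis(TBSO)phenyl]-6-(TBSO)-2-[4-(TBSO)phenyl]-2,3-dihydro-1-benzofuran-5-yl]-8-iodo-5,7-bis(TBSO)-2,3-dihydro-4H-chromen-4-one
Conditions: Rh2(PTTL)4 (dirhodium tetrakis[N-phthaloyl-tert-leucinate], 2 mol %, the enantiomer that gives the (2S) product), CH2Cl2, −40 → 0 °C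
Reagents that add atoms: none
Why: Rh2(PTTL)4, a tetracarboxylate of divalent rhodium, expels N2 from 24 and gives an electrophilic rhodium-bound keto carbene at C3, which inserts into the C2–H bond of the O1–CH2–aryl group through a three-centre transition state with hydride-transfer character, forming C2–C3. The closest known reaction type is the dirhodium-catalysed intramolecular C–H insertion of 2-alkoxyaryl diazoketones next to the ether oxygen, which gives chroman-4-ones. Ring C closes as a six-membered ring by 1,6-insertion (C3, C4, C4a, C8a, O1, C2); no five-membered alternative exists because the 1,5 position is O1 itself. C2 (S) is set by catalyst control, the chiral phthalimido carboxylate wall selecting one of the two C2 hydrogens, and because ring D is already fixed as (2R,3R) any minor C2 epimer is a diastereomer that can be separated. The step needs site selectivity and insertion in preference to attack of O1 on the carbene (oxonium ylide, then [1,2] benzyl shift): the C2–H bond is doubly activated by O1 and by the 2',4'-dioxygenated ring B, O1 is a weakly basic vinylogous-ester oxygen flanked by iodine, the C5 oxygen carries silicon and so offers no competing 1,6 C–H bond, and low temperature in a non-coordinating solvent favours insertion. The aryl iodide, the silyl ethers and ring D should be inert to the carbene.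

Step 18
Reactants: 25 8-iodoflavanone; 26 2-methylbut-1-en-3-yne
Product: 27 (2S)-2-[(2R,3R)-3-[3,5-bis(TBSO)phenyl]-6-(TBSO)-2-[4-(TBSO)phenyl]-2,3-dihydro-1-benzofuran-5-yl]-8-(3-methylbut-3-en-1-yn-1-yl)-5,7-bis(TBSO)-2,3-dihydro-4H-chromen-4-one
Conditions: PdCl2(PPh3)2 (5 mol %), CuI (10 mol %), Et3N/THF, 40 °C, sealed tube
Reagents that add atoms: none
Why: Sonogashira coupling of the aryl iodide with the volatile terminal enyne should proceed under mild amine conditions that do not enolise the flavanone, so C2 is not put at risk.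

Step 19
Reactants: 27 enyne
Product: 28 (2S)-2-[(2R,3R)-3-[3,5-bis(TBSO)phenyl]-6-(TBSO)-2-[4-(TBSO)phenyl]-2,3-dihydro-1-benzofuran-5-yl]-8-[(1Z)-3-methylbuta-1,3-dien-1-yl]-5,7-bis(TBSO)-2,3-dihydro-4H-chromen-4-one
Conditions: Zn(Cu/Ag) (zinc dust activated with Cu(OAc)2 and AgNO3), THF/MeOH/H2O, rt → 40 °C
Reagents that add atoms: none
Why: Boland reduction delivers two hydrogens syn to a conjugated triple bond on the activated zinc surface and stops at the alkene, so the (Z)-diene should form without over-reduction and without touching the ketone.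

Step 20
Reactants: 28 hexa-TBS (Z)-diene
Product: 29 (2S)-2-[(2R,3R)-3-(3,5-dihydroxyphenyl)-6-hydroxy-2-(4-hydroxyphenyl)-2,3-dihydro-1-benzofuran-5-yl]-5,7-dihydroxy-8-[(1Z)-3-methylbuta-1,3-dien-1-yl]-2,3-dihydro-4H-chromen-4-one (CNP0284772.1)
Conditions: Et3N·3HF, Et3N, THF/MeCN, 0 °C → rt
Reagents that add atoms: none
Why: Fluoride-mediated cleavage of the six aryl silyl ethers in an amine-buffered, nearly neutral medium should avoid both base-induced ring opening of the flavanone (loss of C2) and acid-induced cyclisation of the (Z)-dienyl phenol.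

**Compound list**

1 | 5-bromo-2,4-dihydroxybenzaldehyde | O=Cc1cc(Br)c(O)cc1O | starting material
2 | 5-bromo-2-hydroxy-4-(methoxymethoxy)benzaldehyde | O=Cc1cc(Br)c(OCOC)cc1O | intermediate
3 | 4-hydroxybenzyl alcohol | OCc1ccc(O)cc1 | starting material
4 | [4-(methoxymethoxy)phenyl]methanol | OCc1ccc(OCOC)cc1 | intermediate
5 | 5-bromo-4-(methoxymethoxy)-2-{[4-(methoxymethoxy)phenyl]methoxy}benzaldehyde | O=Cc1cc(Br)c(OCOC)cc1OCc1ccc(OCOC)cc1 | intermediate
6 | 5-bromoresorcinol | Oc1cc(O)cc(Br)c1 | starting material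
7 | 1-bromo-3,5-bis(methoxymethoxy)benzene | COCOc1cc(OCOC)cc(Br)c1 | intermediate
8 | [3,5-bis(methoxymethoxy)phenyl]magnesium bromide (not isolated) | COCOc1cc(OCOC)cc([Mg]Br)c1 | intermediate
9 | racemic {5-bromo-4-(methoxymethoxy)-2-[[4-(methoxymethoxy)phenyl]methoxy]phenyl}[3,5-bis(methoxymethoxy)phenyl]methanol | OC(c1cc(OCOC)cc(OCOC)c1)c1cc(Br)c(OCOC)cc1OCc1ccc(OCOC)cc1 | intermediate
10 | {5-bromo-4-(methoxymethoxy)-2-[[4-(methoxymethoxy)phenyl]methoxy]phenyl}[3,5-bis(methoxymethoxy)phenyl]methanone | O=C(c1cc(OCOC)cc(OCOC)c1)c1cc(Br)c(OCOC)cc1OCc1ccc(OCOC)cc1 | intermediate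
11 | hydrazone of ketone 10 (E/Z mixture) | NN=C(c1cc(OCOC)cc(OCOC)c1)c1cc(Br)c(OCOC)cc1OCc1ccc(OCOC)cc1 | intermediate
12 | diaryl diazomethane from 11 (not isolated) | [N-]=[N+]=C(c1cc(OCOC)cc(OCOC)c1)c1cc(Br)c(OCOC)cc1OCc1ccc(OCOC)cc1 | intermediate
13 | (2S,3R)-5-bromo-3-[3,5-bis(methoxymethoxy)phenyl]-6-(methoxymethoxy)-2-[4-(methoxymethoxy)phenyl]-2,3-dihydro-1-benzofuran (cis) | Brc1cc2c(cc1OCOC)O[C@H](c1ccc(OCOC)cc1)[C@@H]2c1cc(OCOC)cc(OCOC)c1 | intermediate
14 | 5-lithio derivative of 13 (not isolated) | [Li]c1cc2c(cc1OCOC)O[C@H](c1ccc(OCOC)cc1)[C@@H]2c1cc(OCOC)cc(OCOC)c1 | intermediate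
15 | (2S,3R)-3-[3,5-bis(methoxymethoxy)phenyl]-6-(methoxymethoxy)-2-[4-(methoxymethoxy)phenyl]-2,3-dihydro-1-benzofuran-5-carbaldehyde (cis) | O=Cc1cc2c(cc1OCOC)O[C@H](c1ccc(OCOC)cc1)[C@@H]2c1cc(OCOC)cc(OCOC)c1 | intermediate
16 | (2R,3R)-3-(3,5-dihydroxyphenyl)-6-hydroxy-2-(4-hydroxyphenyl)-2,3-dihydro-1-benzofuran-5-carbaldehyde (trans) | O=Cc1cc2c(cc1O)O[C@@H](c1ccc(O)cc1)[C@@H]2c1cc(O)cc(O)c1 | intermediate
17 | (2R,3R)-3-[3,5-bis(TBSO)phenyl]-6-(TBSO)-2-[4-(TBSO)phenyl]-2,3-dihydro-1-benzofuran-5-carbaldehyde | O=Cc1cc2c(cc1O[Si](C)(C)C(C)(C)C)O[C@@H](c1ccc(O[Si](C)(C)C(C)(C)C)cc1)[C@@H]2c1cc(O[Si](C)(C)C(C)(C)C)cc(O[Si](C)(C)C(C)(C)C)c1 | intermediate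
18 | [(2R,3R)-3-[3,5-bis(TBSO)phenyl]-6-(TBSO)-2-[4-(TBSO)phenyl]-2,3-dihydro-1-benzofuran-5-yl]methanol | OCc1cc2c(cc1O[Si](C)(C)C(C)(C)C)O[C@@H](c1ccc(O[Si](C)(C)C(C)(C)C)cc1)[C@@H]2c1cc(O[Si](C)(C)C(C)(C)C)cc(O[Si](C)(C)C(C)(C)C)c1 | intermediate
19 | 2,4,6-trihydroxyacetophenone | CC(=O)c1c(O)cc(O)cc1O | starting material
20 | 1-[2-hydroxy-4,6-bis(TBSO)phenyl]ethanone | CC(=O)c1c(O)cc(O[Si](C)(C)C(C)(C)C)cc1O[Si](C)(C)C(C)(C)C | intermediate
21 | 1-[2-hydroxy-3-iodo-4,6-bis(TBSO)phenyl]ethanone | CC(=O)c1c(O)c(I)c(O[Si](C)(C)C(C)(C)C)cc1O[Si](C)(C)C(C)(C)C | intermediate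
22 | methyl ketone: 1-[2-{[(2R,3R)-dihydrobenzofuran-5-yl]methoxy}-3-iodo-4,6-bis(TBSO)phenyl]ethanone (aryl groups as in 18) | CC(=O)c1c(O[Si](C)(C)C(C)(C)C)cc(O[Si](C)(C)C(C)(C)C)c(I)c1OCc1cc2c(cc1O[Si](C)(C)C(C)(C)C)O[C@@H](c1ccc(O[Si](C)(C)C(C)(C)C)cc1)[C@@H]2c1cc(O[Si](C)(C)C(C)(C)C)cc(O[Si](C)(C)C(C)(C)C)c1 | intermediate
23 | trifluoroacetyl ketone: 4,4,4-trifluoro-1-aryl-butane-1,3-dione from 22 (not isolated) | O=C(CC(=O)C(F)(F)F)c1c(O[Si](C)(C)C(C)(C)C)cc(O[Si](C)(C)C(C)(C)C)c(I)c1OCc1cc2c(cc1O[Si](C)(C)C(C)(C)C)O[C@@H](c1ccc(O[Si](C)(C)C(C)(C)C)cc1)[C@@H]2c1cc(O[Si](C)(C)C(C)(C)C)cc(O[Si](C)(C)C(C)(C)C)c1 | intermediate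
24 | diazomethyl ketone: 2-diazo-1-aryl-ethanone from 22 (key-step precursor) | [N-]=[N+]=CC(=O)c1c(O[Si](C)(C)C(C)(C)C)cc(O[Si](C)(C)C(C)(C)C)c(I)c1OCc1cc2c(cc1O[Si](C)(C)C(C)(C)C)O[C@@H](c1ccc(O[Si](C)(C)C(C)(C)C)cc1)[C@@H]2c1cc(O[Si](C)(C)C(C)(C)C)cc(O[Si](C)(C)C(C)(C)C)c1 | intermediate
25 | hexa-TBS (2S)-8-iodoflavanone (key-step product) | Ic1c(O[Si](C)(C)C(C)(C)C)cc(O[Si](C)(C)C(C)(C)C)c2c1O[C@H](c1cc3c(cc1O[Si](C)(C)C(C)(C)C)O[C@@H](c1ccc(O[Si](C)(C)C(C)(C)C)cc1)[C@@H]3c1cc(O[Si](C)(C)C(C)(C)C)cc(O[Si](C)(C)C(C)(C)C)c1)CC2=O | intermediate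
26 | 2-methylbut-1-en-3-yne | C=C(C)C#C | starting material
27 | hexa-TBS (2S)-8-(3-methylbut-3-en-1-yn-1-yl)flavanone | C=C(C)C#Cc1c(O[Si](C)(C)C(C)(C)C)cc(O[Si](C)(C)C(C)(C)C)c2c1O[C@H](c1cc3c(cc1O[Si](C)(C)C(C)(C)C)O[C@@H](c1ccc(O[Si](C)(C)C(C)(C)C)cc1)[C@@H]3c1cc(O[Si](C)(C)C(C)(C)C)cc(O[Si](C)(C)C(C)(C)C)c1)CC2=O | intermediate
28 | hexa-TBS (2S)-8-[(1Z)-3-methylbuta-1,3-dien-1-yl]flavanone | C=C(C)/C=C\c1c(O[Si](C)(C)C(C)(C)C)cc(O[Si](C)(C)C(C)(C)C)c2c1O[C@H](c1cc3c(cc1O[Si](C)(C)C(C)(C)C)O[C@@H](c1ccc(O[Si](C)(C)C(C)(C)C)cc1)[C@@H]3c1cc(O[Si](C)(C)C(C)(C)C)cc(O[Si](C)(C)C(C)(C)C)c1)CC2=O | intermediate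
29 | CNP0284772.1, (2S)-2-[(2R,3R)-3-(3,5-dihydroxyphenyl)-6-hydroxy-2-(4-hydroxyphenyl)-2,3-dihydro-1-benzofuran-5-yl]-5,7-dihydroxy-8-[(1Z)-3-methylbuta-1,3-dien-1-yl]-2,3-dihydro-4H-chromen-4-one | C=C(C)/C=C\c1c(O)cc(O)c2c1O[C@H](c1cc3c(cc1O)O[C@@H](c1ccc(O)cc1)[C@@H]3c1cc(O)cc(O)c1)CC2=O | target

**Step count and risks**

Total steps: 20. Longest linear sequence: 16 (steps 1, 3, 5 to 12, 15 to 20).

Steps most likely to fail:

1. Step 17 (key step). The carbene may be captured by the lone pair of O1, followed by a [1,2] shift of the electron-rich benzyl group, or the catalyst may discriminate poorly between the two C2 hydrogens. The fallback closes ring C at O1–C2 by polar chemistry and sets out from phenol 21 and aldehyde 17. The dilithium derivative of 21 (LiN(SiMe3)2, 2.2 equiv, THF, −78 °C) is added to 17 in an aldol reaction and quenched cold with AcOH. This gives the β-hydroxy ketone 3-hydroxy-1-[2-hydroxy-3-iodo-4,6-bis(TBSO)phenyl]-3-[(2R,3R)-dihydrobenzofuran-5-yl]propan-1-one F1 as a mixture of carbinol epimers. Intramolecular Mitsunobu etherification (PPh3, DIAD, THF, 0 °C) then forms the O1–C2 bond and should give 25 together with its (2R) epimer F2. These are diastereomers because ring D is fixed, so separation on silica should be possible, and the route is rejoined at 25.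

2. Step 15. Etherification at the hindered, chelated phenol may be slow, so that ionisation and self-condensation of the activated electron-rich benzylic alcohol take over. The fallback sets out from alcohol 18, which is converted into the benzylic chloride F3 (MsCl, Et3N, LiCl, THF, 0 °C, used crude). Phenol 21 is then alkylated with F3 in a Williamson ether synthesis (K2CO3, Bu4NI cat., dry acetone, rt), and the route is rejoined at 22.

3. Step 19. Hydrogen transfer to the hindered, very lipophilic enyne may stall in the aqueous medium, or over-reduction and partial Z to E isomerisation may occur. The fallback sets out from iodide 25 and enyne 26 and bypasses 27. Rhodium-catalysed trans-hydroboration of 26 ([Rh(cod)Cl]2, P(i-Pr)3, Et3N, pinacolborane, cyclohexane, rt) should give the (Z)-dienylboronate 4,4,5,5-tetramethyl-2-[(1Z)-3-methylbuta-1,3-dien-1-yl]-1,3,2-dioxaborolane F4. Suzuki–Miyaura coupling of F4 with 25 (Pd(PPh3)4, K3PO4, THF/H2O, 40 °C) proceeds with retention of alkene geometry, and the route is rejoined at 28.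

**Further compounds**

F1 | step 17 | 3-hydroxy-1-[2-hydroxy-3-iodo-4,6-bis(TBSO)phenyl]-3-[(2R,3R)-3-[3,5-bis(TBSO)phenyl]-6-(TBSO)-2-[4-(TBSO)phenyl]-2,3-dihydro-1-benzofuran-5-yl]propan-1-one (carbinol epimers) | O=C(CC(O)c1cc2c(cc1O[Si](C)(C)C(C)(C)C)O[C@@H](c1ccc(O[Si](C)(C)C(C)(C)C)cc1)[C@@H]2c1cc(O[Si](C)(C)C(C)(C)C)cc(O[Si](C)(C)C(C)(C)C)c1)c1c(O)c(I)c(O[Si](C)(C)C(C)(C)C)cc1O[Si](C)(C)C(C)(C)C
F2 | step 17 | (2R) epimer of 25 | Ic1c(O[Si](C)(C)C(C)(C)C)cc(O[Si](C)(C)C(C)(C)C)c2c1O[C@@H](c1cc3c(cc1O[Si](C)(C)C(C)(C)C)O[C@@H](c1ccc(O[Si](C)(C)C(C)(C)C)cc1)[C@@H]3c1cc(O[Si](C)(C)C(C)(C)C)cc(O[Si](C)(C)C(C)(C)C)c1)CC2=O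
F3 | step 15 | (2R,3R)-5-(chloromethyl)-3-[3,5-bis(TBSO)phenyl]-6-(TBSO)-2-[4-(TBSO)phenyl]-2,3-dihydro-1-benzofuran | ClCc1cc2c(cc1O[Si](C)(C)C(C)(C)C)O[C@@H](c1ccc(O[Si](C)(C)C(C)(C)C)cc1)[C@@H]2c1cc(O[Si](C)(C)C(C)(C)C)cc(O[Si](C)(C)C(C)(C)C)c1
F4 | step 19 | 4,4,5,5-tetramethyl-2-[(1Z)-3-methylbuta-1,3-dien-1-yl]-1,3,2-dioxaborolane | C=C(C)/C=C\B1OC(C)(C)C(C)(C)O1
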